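The dusk run ends with more product per starting material than the winter run: the ratio c(product)/c(starting material) reads 2.60 at 144 h in dusk, against 2.02 at 40.0 h in winter. Call the dusk value the stall ratio: a reading at 40 °C, carrying the scatter of its two readings.

common to all: starting material 41 mM; free enzyme 41 µM

|  | protic impurity | temperature | remark | time |
|---|---|---|---|---|
| dusk | 12.3 mM | 40 °C | the very flask that is asked about, followed so far |  |
| winter | 6.2 mM | 46 °C | run made earlier |  |
| flask | 12.3 mM | 40 °C |  | 8.0 d |

| run | time / h | product / % | starting material / % |
|---|---|---|---|
| dusk | 20.0 | 51.5 | 30.9 |
| dusk | 60.0 | 55.4 | 20.1 |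
| dusk | 96.0 | 52.6 | 20.4 |
| dusk | 144 | 52.0 | 20.0 |
| winter | 5.00 | 36.4 | 60.0 |
| winter | 15.0 | 59.4 | 31.6 |
| winter | 25.0 | 59.9 | 28.4 |
| winter | 40.0 | 57.2 | 28.3 |

(standard deviation of a reading: 1 percentage point)

- south-west: at 8.0 d add free enzyme, 100 % of the amount charged, then wait 15 d
- south-east: change nothing and wait 15 d more
- north-west: at 8.0 d take out 90 % of the product then present, then wait 15 d

- product taken out counts as made
- what may be going on: free enzyme -> unfolded enzyme; starting material + free enzyme <-> complex; starting material + protic impurity -> quenched substrate; complex <-> free enzyme + product
- additions bring no volume worth counting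

* product, in percent of the starting material first charged, at 8.0 d
* which option adds most product ("none" when 2 percentage points or less is all one gets) (south-west / south-east / north-west / none)
* product present, with what was taken out counted in, in percent of the starting material first charged, after south-west
* product present, with what was taken out counted in, in percent of the starting material first charged, after north-west

Two chemists stand at the board over the asked flask, which is dusk followed on. The first says the stall is an equilibrium (thermodynamic control), with the enzyme still working both ways. The second says the enzyme has unfolded and the flat product marks a dead catalyst, so product taken out in north-west is not remade and the best option is none. The first answers from dusk: starting material goes from 20.1 % to 20.0 % while product goes from 55.4 % to 52.0 %, so product is still being drawn back through the enzyme.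

My reckoning takes the first side and freezes two things. One is the ratio. The other is the quenched substrate, set by the protic impurity, the limiting reagent of the quench, at 30.0 % of the starting material. The enzyme charge is 0.100 % of the starting material, so the complex drops out of the balance. The pool is then 70.0 %, and product takes the share 72.2 % of it, which gives 50.6 % at 8.0 d. Added enzyme leaves pool and ratio as they are. North-west takes out 45.5 %, the rest of the pool divides again, and the total is 63.2 %, a gain of 13 percentage points.

The forecast takes the same side: “this looks like an equilibrium stall and not a dead enzyme”. It gives 51 %, then 51 % after south-west and 62 % after north-west, with north-west as best, so its last figure stands below mine.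

The simulation gives 51.3 %, 50.8 % and 63.5 %, with north-west as best at 12 points, and the forecast holds.

    free enzyme → unfolded enzyme (k = 8.96 × 10⁻⁴ h⁻¹, Ea = 261 kJ mol⁻¹)
    starting material + free enzyme ⇌ complex (K = 35.9 M⁻¹, k = 7.46 × 10⁵ M⁻¹ h⁻¹, Ea = 36.0 kJ mol⁻¹, ΔH = 31.0 kJ mol⁻¹)
    starting material + protic impurity → quenched substrate (k = 2.13 M⁻¹ h⁻¹, Ea = 77.0 kJ mol⁻¹)
    complex ⇌ free enzyme + product (K = 0.0740 M, k = 81.0 h⁻¹, Ea = 75.0 kJ mol⁻¹, ΔH = −65.0 kJ mol⁻¹)
    (constants at 40 °C)

The second chemist's view comes nearer later in the asked flask: unfolded enzyme is 12.1 % at 192 h and 73.7 % at 1920 h, with free enzyme then at 20.5 % and complex at 5.77 %. The answer to "now" moves away from the forecast's figure with the protic impurity: at 9.36 mM or 15.3 mM it has moved 5 points. Counting the impurity still left, the share times the pool gives 51.0 % in the asked flask at 8.0 d. The same reckoning on a neighbour flask charged with 31 mM of protic impurity gives 23.0 %. That neighbour flask itself holds 23.4 % of product, with 9.8 % of its protic impurity left.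

The numbers in the tables are simulated for an exercise; scatter was added.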